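**Plan**

1. Retrosynthesis: the C5 methyl ether is cut last (O–CH3). The cyclohexa-2,4-dienone ring is then cut at C4–C5 and C3a–C7a together, giving a furan (C7a, C7, C6, C5 plus the oxygen on C5) and an alkyne (C3a≡C4) joined through O1–C2–C3.
2. Enabling feature: C5 and C7a both carry oxygen and flank C6(=O)–C7H in a 1,4 relation, so the dienone ring is an opened 7-oxanorbornadiene. The furan ring oxygen is a temporary bridge that ends as the C5 oxygen, and a silyl group on O6 temporarily carries the ketone.
3. Forward order: anti homopropargylic alcohol (C2, C3) → γ-chloro β-keto ester → 5-alkoxyfuran-3(2H)-one → C-allylation → silyloxyfuran → intramolecular furan Diels–Alder reaction with bridge opening (dihydrofuran ring and six-membered ring together) → O-methylation.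
4. Stereochemistry: C2 and C3 come from a Marshall propargylation of 3,4,5-trimethoxybenzaldehyde with the mesylate of (R)-but-3-yn-2-ol (reagent control, anti). C5 is set in the cycloaddition by the furan face that the tethered alkyne reaches, and its C–O bond is never broken afterwards.

Key step: step 7

Remark: the benzofuran locants of the target (O1, C2, C3, C3a, C4 to C7, C7a) are used for the corresponding atoms of all intermediates.

**Route**

Step 1
Reactants: 1 (R)-but-3-yn-2-ol
Product: 2 (R)-but-3-yn-2-yl methanesulfonate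
Conditions: MsCl, Et3N, CH2Cl2, −78 to 0 °C
Reagents that add atoms: methanesulfonyl chloride, CS(=O)(=O)Cl
Why: Sulfonylation at oxygen (mesylate formation) does not touch the C–O stereocentre, so the (R) configuration is kept.

Step 2
Reactants: 2 (R)-but-3-yn-2-yl methanesulfonate; 3 3,4,5-trimethoxybenzaldehyde
Product: 4 (1S,2S)-2-methyl-1-(3,4,5-trimethoxyphenyl)but-3-yn-1-ol
Conditions: Pd(OAc)2 (5 mol %), PPh3 (5 mol %), Et2Zn (3 equiv), THF, −20 °C; aq. NH4Cl
Reagents that add atoms: none
Why: Marshall propargylation: zerovalent palladium formed in situ displaces the mesylate anti (SN2′), transmetalation gives a configurationally defined allenylzinc that adds to the aldehyde through a closed SE2′ transition state, so the (R)-mesylate should fix (S) at the methyl-bearing carbon and the anti preference of the closed transition state should fix (S) at the carbinol carbon.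

Step 3
Reactants: 5 Meldrum's acid; 6 chloroacetyl chloride
Product: 7 chloroacetyl Meldrum's acid (enol form)
Conditions: pyridine (2 equiv), CH2Cl2, 0 °C to rt; dilute HCl wash
Reagents that add atoms: none
Why: C-acylation of Meldrum's acid by the acid chloride (Oikawa–Yonemitsu acylation), the product resting as its enol.

Step 4
Reactants: 4 (1S,2S)-2-methyl-1-(3,4,5-trimethoxyphenyl)but-3-yn-1-ol; 7 chloroacetyl Meldrum's acid
Product: 8 (1S,2S)-2-methyl-1-(3,4,5-trimethoxyphenyl)but-3-yn-1-yl 4-chloro-3-oxobutanoate
Conditions: PhMe, 80 °C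
Reagents that add atoms: none
Why: Thermal loss of acetone from the acyl Meldrum's acid gives an acylketene that is trapped by the secondary alcohol and then loses CO2 (Oikawa β-keto ester synthesis), an O-acylation that leaves both stereocentres untouched.

Step 5
Reactants: 8 (1S,2S)-2-methyl-1-(3,4,5-trimethoxyphenyl)but-3-yn-1-yl 4-chloro-3-oxobutanoate
Product: 9 5-{[(1S,2S)-2-methyl-1-(3,4,5-trimethoxyphenyl)but-3-yn-1-yl]oxy}furan-3(2H)-one
Conditions: Et3N (1.2 equiv), MeCN (0.02 M), 0 °C to rt
Reagents that add atoms: none
Why: The β-keto ester enolate closes through its ester-carbonyl oxygen onto the chloromethyl carbon (5-exo-tet O-alkylation, the classical furan-3(2H)-one ring closure of γ-halo β-dicarbonyl compounds), dilution disfavouring intermolecular C-alkylation.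

Step 6
Reactants: 9 5-{[(1S,2S)-2-methyl-1-(3,4,5-trimethoxyphenyl)but-3-yn-1-yl]oxy}furan-3(2H)-one
Product: 10 2-(prop-2-en-1-yl)-5-{[(1S,2S)-2-methyl-1-(3,4,5-trimethoxyphenyl)but-3-yn-1-yl]oxy}furan-3(2H)-one
Conditions: LiN(SiMe3)2 (1.05 equiv), THF, −78 °C; allyl bromide, −78 to 0 °C
Reagents that add atoms: allyl bromide, C=CCBr
Why: The furanone C2–H (far more acidic than the alkyne C–H, its anion being an aromatic 3-furanolate) is removed selectively and the enolate is C-allylated (enolate alkylation; any O-allyl ether converges by Claisen rearrangement), the new C2 centre being formed without control and erased in step 7.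

Step 7
Reactants: 10 2-(prop-2-en-1-yl)-5-{[(1S,2S)-2-methyl-1-(3,4,5-trimethoxyphenyl)but-3-yn-1-yl]oxy}furan-3(2H)-one
Product: 14 (2S,3S,5R)-5-hydroxy-3-methyl-5-(prop-2-en-1-yl)-2-(3,4,5-trimethoxyphenyl)-2,3-dihydro-1-benzofuran-6(5H)-one, via silyloxyfuran 11 (not isolated), via oxygen-bridged cycloadduct 12 (not isolated), via silyl ether 13 (not isolated)
Conditions: Me3SiOTf (1.2 equiv), Et3N (3 equiv), PhMe, 0 °C; then 90 °C (degassed, sealed); then citric acid, MeOH, 0 °C
Reagents that add atoms: none
Why: Proposed new method: O-silylation aromatises 10 to the 2-alkoxy-4-silyloxyfuran 11, whose carbons C7a–C7–C6–C5 form a diene locked s-cis that adds the tethered alkyne C3a≡C4 in an intramolecular furan Diels–Alder reaction (C3a–C7a and C4–C5 formed suprafacially, 12); the oxygen bridge then opens at its acetal-type C7a–O bond under the push of O1 and of the silyl enol ether, and a 1,4 oxygen-to-oxygen silyl shift quenches the dipole to dienone 13, which cannot aromatise because C5 is quaternary, so the furan oxygen stays on C5. The closest known reactions are the intramolecular furan Diels–Alder and bridge-opening cascades of 2-amino- and 2-amidofurans carrying tethered alkenes or alkynes, which end in indolines, phenols or cyclohexenones; an oxygen-tethered 2-alkoxy-4-silyloxyfuran that ends in a cyclohexa-2,4-dienone is not precedented. The dihydrofuran ring closes as the fused five-membered ring of the cycloaddition through the three-atom tether O1–C2–C3 (bond C3a–C7a), and the six-membered ring closes by the [4+2] union itself. C5 is the only new stereocentre that is kept: it is set by the furan face that the alkyne reaches, and the trans-2-aryl-3-methyl tether is expected to fold as an envelope with both groups pseudo-equatorial and C2 tipped toward the open side of the oxygen bridge, which puts the C3 methyl group on the bridge side and therefore cis to the C5 oxygen, that is (5R); C2 and C3 are not touched. The step needs the alkyne to reach the furan and not the allyl group (secured by the tether, only C3a can reach C7a), the bridge to open toward C7a (secured by its two oxygen donors) and a temperature below the onset of [3,3] shifts of the allyl dienone; the facial bias is the least certain element and the C5 epimer, if formed, would be removed by chromatography.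

Step 8
Reactants: 14 (2S,3S,5R)-5-hydroxy-3-methyl-5-(prop-2-en-1-yl)-2-(3,4,5-trimethoxyphenyl)-2,3-dihydro-1-benzofuran-6(5H)-one
Product: 15 (2S,3S,5R)-5-methoxy-3-methyl-5-(prop-2-en-1-yl)-2-(3,4,5-trimethoxyphenyl)-2,3-dihydro-1-benzofuran-6(5H)-one
Conditions: MeOTf (3 equiv), 2,6-di-tert-butyl-4-methylpyridine (4 equiv), CH2Cl2, 0 °C to rt
Reagents that add atoms: methyl trifluoromethanesulfonate, COS(=O)(=O)C(F)(F)F
Why: O-methylation of the neutral tertiary hydroxyl with a hindered pyridine as proton acceptor (Williamson-type alkylation without alkoxide formation) keeps the C5–O bond and hence (5R), and avoids the anionic oxy-Cope shift of the allyl group that a free alkoxide would invite.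

**Compound list**

1 | (R)-but-3-yn-2-ol | C#C[C@@H](C)O | starting material
2 | (R)-but-3-yn-2-yl methanesulfonate | C#C[C@@H](C)OS(C)(=O)=O | intermediate
3 | 3,4,5-trimethoxybenzaldehyde | O=Cc1cc(OC)c(OC)c(OC)c1 | starting material
4 | (1S,2S)-2-methyl-1-(3,4,5-trimethoxyphenyl)but-3-yn-1-ol (anti) | O[C@H](c1cc(OC)c(OC)c(OC)c1)[C@H](C#C)C | intermediate
5 | Meldrum's acid (2,2-dimethyl-1,3-dioxane-4,6-dione) | CC1(C)OC(=O)CC(=O)O1 | starting material
6 | chloroacetyl chloride | ClCC(=O)Cl | starting material
7 | 5-(2-chloro-1-hydroxyethylidene)-2,2-dimethyl-1,3-dioxane-4,6-dione (chloroacetyl Meldrum's acid, enol form) | CC1(C)OC(=O)C(=C(O)CCl)C(=O)O1 | intermediate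
8 | (1S,2S)-2-methyl-1-(3,4,5-trimethoxyphenyl)but-3-yn-1-yl 4-chloro-3-oxobutanoate | ClCC(=O)CC(=O)O[C@H](c1cc(OC)c(OC)c(OC)c1)[C@H](C#C)C | intermediate
9 | 5-{[(1S,2S)-2-methyl-1-(3,4,5-trimethoxyphenyl)but-3-yn-1-yl]oxy}furan-3(2H)-one | O=C1COC(O[C@H](c2cc(OC)c(OC)c(OC)c2)[C@H](C#C)C)=C1 | intermediate
10 | 2-(prop-2-en-1-yl)-5-{[(1S,2S)-2-methyl-1-(3,4,5-trimethoxyphenyl)but-3-yn-1-yl]oxy}furan-3(2H)-one (both epimers at the furanone C2) | O=C1C(CC=C)OC(O[C@H](c2cc(OC)c(OC)c(OC)c2)[C@H](C#C)C)=C1 | intermediate
11 | trimethyl{[2-(prop-2-en-1-yl)-5-{[(1S,2S)-2-methyl-1-(3,4,5-trimethoxyphenyl)but-3-yn-1-yl]oxy}furan-3-yl]oxy}silane | C=CCc1oc(O[C@H](c2cc(OC)c(OC)c(OC)c2)[C@H](C#C)C)cc1O[Si](C)(C)C | intermediate (not isolated)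
12 | oxygen-bridged cycloadduct: 7-oxabicyclo[2.2.1]hepta-2,5-diene with bridgeheads C5 (allyl) and C7a (O1), OSiMe3 on C6, fused at C7a–C3a to the (2S,3S)-tetrahydrofuran ring, C3 methyl on the side of the oxygen bridge | C=CC[C@@]12O[C@]3(O[C@H](c4cc(OC)c(OC)c(OC)c4)[C@@H](C)C3=C1)C=C2O[Si](C)(C)C | intermediate (not isolated)
13 | (2S,3S,5R)-3-methyl-5-(prop-2-en-1-yl)-2-(3,4,5-trimethoxyphenyl)-5-[(trimethylsilyl)oxy]-2,3-dihydro-1-benzofuran-6(5H)-one | C=CC[C@@]1(O[Si](C)(C)C)C=C2C(=CC1=O)O[C@H](c1cc(OC)c(OC)c(OC)c1)[C@H]2C | intermediate (not isolated)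
14 | (2S,3S,5R)-5-hydroxy-3-methyl-5-(prop-2-en-1-yl)-2-(3,4,5-trimethoxyphenyl)-2,3-dihydro-1-benzofuran-6(5H)-one | C=CC[C@@]1(O)C=C2C(=CC1=O)O[C@H](c1cc(OC)c(OC)c(OC)c1)[C@H]2C | intermediate
15 | (2S,3S,5R)-5-methoxy-3-methyl-5-(prop-2-en-1-yl)-2-(3,4,5-trimethoxyphenyl)-2,3-dihydro-1-benzofuran-6(5H)-one | C=CC[C@@]1(OC)C=C2C(=CC1=O)O[C@H](c1cc(OC)c(OC)c(OC)c1)[C@H]2C | target

**Step count and risks**

Total step count: 8. Longest linear sequence: 7 steps (steps 1, 2, 4, 5, 6, 7, 8, from compound 1; step 3 is a one-step side branch).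

Steps most likely to fail:

1. Step 7 (Proposed new method). What may go wrong: the cycloaddition may be too slow below the temperature at which the allyl dienone undergoes [3,3] shifts; the benzylic 2-alkoxyfuran may ionise or desilylate on heating; and the two furan faces may be poorly discriminated, or discriminated in the wrong sense.

2. Step 8. What may go wrong: slow alkylation of the hindered tertiary hydroxyl, with competing methylation at the carbonyl oxygen of the vinylogous ester. The fallback sets out from 14 and returns at 15, and uses the shift that the direct methylation avoids. KN(SiMe3)2 with 18-crown-6 (THF, −78 to 0 °C) triggers an anionic oxy-Cope rearrangement that moves the allyl group suprafacially from C5 to C3a and leaves the potassium enolate of the 3a-allyl-5-hydroxy dienone F1. Me2SO4 O-methylates this unhindered enolate to the 3a-allyl-5-methoxy dienone F2 (burchellin-type skeleton). Warming F2 (PhMe, about 100 °C) should return the allyl group suprafacially to C5 by Cope rearrangement, the thermal course reported for 3a-allyl hydrobenzofuranoid neolignans, so that the allyl group re-enters on the face it left and 15 results.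

3. Step 5. What may go wrong: intermolecular C-alkylation of the enolate by the primary chloride (self-condensation) may outrun ring closure through oxygen. The fallback sets out from 4 (together with 5) and returns at 10, bypassing steps 5 and 6. Commercial DL-2-aminopent-4-enoic acid is converted (NaNO2, KBr, aqueous HBr, 0 °C) into 2-bromopent-4-enoic acid F3. This is condensed with Meldrum's acid 5 (DCC, DMAP, CH2Cl2) to the acyl Meldrum's acid F4. Alcoholysis with 4 (PhMe, 80 °C) gives the γ-bromo β-keto ester F5. Its secondary bromide resists intermolecular attack and, with K2CO3 in acetone, should close through oxygen directly to 10, the allyl group being already in place.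

**Further compounds**

F1 | step 8 | (2S,3S,3aS)-5-hydroxy-3-methyl-3a-(prop-2-en-1-yl)-2-(3,4,5-trimethoxyphenyl)-3,3a-dihydro-1-benzofuran-6(2H)-one (formed as its potassium enolate, not isolated) | C=CC[C@]12C=C(O)C(=O)C=C1O[C@H](c1cc(OC)c(OC)c(OC)c1)[C@H]2C
F2 | step 8 | (2S,3S,3aS)-5-methoxy-3-methyl-3a-(prop-2-en-1-yl)-2-(3,4,5-trimethoxyphenyl)-3,3a-dihydro-1-benzofuran-6(2H)-one | C=CC[C@]12C=C(OC)C(=O)C=C1O[C@H](c1cc(OC)c(OC)c(OC)c1)[C@H]2C
F3 | step 5 | 2-bromopent-4-enoic acid (racemic) | C=CCC(Br)C(=O)O
F4 | step 5 | 5-(2-bromo-1-hydroxypent-4-en-1-ylidene)-2,2-dimethyl-1,3-dioxane-4,6-dione (enol form) | CC1(C)OC(=O)C(=C(O)C(Br)CC=C)C(=O)O1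
F5 | step 5 | (1S,2S)-2-methyl-1-(3,4,5-trimethoxyphenyl)but-3-yn-1-yl 4-bromo-3-oxohept-6-enoate (both C4 epimers) | C=CCC(Br)C(=O)CC(=O)O[C@H](c1cc(OC)c(OC)c(OC)c1)[C@H](C#C)C
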